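What is left of the left-handed substrate at the end is the cheapest clock you have, so read it first.

all flasks: left-handed substrate 0.10 M; right-handed substrate 0.10 M; precatalyst 1 mol%; impurity 0.64 mM; added ligand 3.4 mM

| charge | coupling partner | free catalyst | remark | time |
|---|---|---|---|---|
| north | 2 equiv | 5.7 mol% | run made earlier |  |
| west | 2 equiv | 7.3 mol% | run made earlier |  |
| Wednesday's | 2.00 equiv | 4.7 mol% |  | 30 h |
| Thursday's | 2.00 equiv | 14 mol% |  | 30 h |

| run | time / h | right-handed product / % | right-handed substrate / % | left-handed product / % | left-handed substrate / % |
|---|---|---|---|---|---|
| north | 2.50 | 1.4 | 48.4 | 5.4 | 45.1 |
| north | 5.00 | 2.5 | 47.3 | 9.2 | 41.1 |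
| north | 8.00 | 4.1 | 45.6 | 12.5 | 38.1 |
| north | 15.0 | 7.1 | 43.5 | 18.6 | 32.4 |
| north | 30.0 | 9.9 | 39.2 | 26.6 | 24.9 |
| west | 2.50 | 2.3 | 47.9 | 7.0 | 42.9 |
| west | 5.00 | 2.8 | 46.4 | 11.2 | 39.0 |
| west | 8.00 | 5.1 | 44.6 | 15.2 | 34.9 |
| west | 15.0 | 8.2 | 41.7 | 21.8 | 28.4 |
| west | 30.0 | 12.6 | 35.8 | 30.9 | 20.3 |

(each reading ± 0.3 percentage points)

- free catalyst is single-handed; left-handed substrate and right-handed substrate are mirror images of each other, charged as a racemate, each of them at the stated concentration
- the analysis behind the earlier runs scatters by 0.3 percentage points, standard deviation
- what may be going on: coupling partner + free catalyst + left-handed substrate -> free catalyst + left-handed product; coupling partner + free catalyst + right-handed substrate -> free catalyst + right-handed product; left-handed substrate + racemization catalyst <-> right-handed substrate + racemization catalyst; racemization catalyst + impurity -> spent catalyst; free catalyst + added ligand <-> idle complex; precatalyst -> racemization catalyst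

1. which of these there is most of at the end, counted by the substrate in it, Wednesday's (left-handed substrate / right-handed substrate / left-handed product / right-handed product)
2. which of these there is most of at the end, counted by the substrate in it, Thursday's (left-handed substrate / right-handed substrate / left-handed product / right-handed product)
3. final amount of the leader among these, as a percentage of the left-handed substrate and right-handed substrate together charged, in Wednesday's
4. final amount of the leader among these, as a percentage of the left-handed substrate and right-handed substrate together charged, in Thursday's

Call exposure the logarithm of charged over left, with each hand charged at half of the total. At 30.0 h, north stands at 0.697 and west at 0.901. Exposure of the left-handed substrate over exposure of the right-handed substrate, pooled over both runs, is the apparent selectivity 2.77, a reading with any racemization in it, not the selectivity factor of the coupling itself. In north, left-handed substrate plus left-handed product comes to 51.5%, so take that product as half minus its substrate.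

Exposure per loading is about the same in north as in west. Scaling to Wednesday's gives 0.578. That leaves 40.6% right-handed substrate, 28.1% left-handed substrate and 21.9% left-handed product, so right-handed substrate leads.

The same scaling gives Thursday's 1.72, but 14 mol% lies far beyond both runs, and this is the weak link. Reforge it. Partner and substrates were charged equally in total, so the percent converted is the percent of partner used. Its mean share, taken between start and end, is 0.818 in north, 0.782 in west and, from the crude exposure, 0.679 in Thursday's. The added ligand holds free catalyst as idle complex, so treat that binding as quickly settled and subtract a steady loss of loading. Exposure over mean partner, run back through north and west, reads a loss of 1.1 mol%. Thursday's exposure becomes 1.63, which gives 40.2% left-handed product against 27.8% right-handed substrate, so the product leads.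

The forecast says right-handed substrate at 41.5% for Wednesday's and left-handed product at 45% for Thursday's, and it notes “so racemization is weak”.

The flasks give right-handed substrate at 40.6% on Wednesday's and left-handed product at 41.3% on Thursday's.

    coupling partner + free catalyst + left-handed substrate → free catalyst + left-handed product (k = 42.8 L² mol⁻² h⁻¹)
    coupling partner + free catalyst + right-handed substrate → free catalyst + right-handed product (k = 13.0 L² mol⁻² h⁻¹)
    left-handed substrate + racemization catalyst ⇌ right-handed substrate + racemization catalyst, rate k3*[racemization catalyst]*[left-handed substrate] forward; the back reaction follows from the equilibrium constant (k = 15.5 L mol⁻¹ h⁻¹)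
    racemization catalyst + impurity → spent catalyst (k = 2470 L mol⁻¹ h⁻¹)
    free catalyst + added ligand ⇌ idle complex (K = 750 L mol⁻¹, k = 26.5 L mol⁻¹ h⁻¹)
    precatalyst → racemization catalyst (k = 0.108 h⁻¹)

In Thursday's, idle complex formed early, with half its turnover done by 1.76 h, while the left-handed coupling reached that mark at 6.08 h. The coupling ran on with 38.8% of the coupling partner still free at the end. Put Thursday's 10.2% left-handed substrate through 2.77 and you get 28.2% right-handed substrate, against 28.6% in the flask. The neighbour of Thursday's with 1.20 equiv of coupling partner ends with 20.8% left-handed substrate, the same apparent selectivity gives 36.4% right-handed substrate, and that flask holds 36.6%.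

(The readings come from a simulation from invented constants, and the scatter is random.)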